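**Plan**

1. Cuts: the two silyl ethers; then C2'–C3' and O1'–C6' of the dihydropyranone (acetaldehyde + coumarin-bound 1,3-bis(silyloxy)diene); then coumarin O1–C2 and C3–C4 (salicylaldehyde + triacetic acid lactone); then the aryl–CHO, aryl–CH3 and aryl–side-chain bonds (aryl bromides + (2R,3R)-2,3-epoxybutane).
2. Enabling feature: the 2-methyl-2,3-dihydro-4H-pyran-4-one ring (O1', C2'–C6'), joined through C6' to coumarin C3 and carrying its only stereocentre at C2' beside O1', is the formal cycloadduct of an aldehyde and a 1,3-dioxygenated diene.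
3. Forward order: side chain onto the arene, then ring methyl and aldehyde, then the coumarin ring, last the dihydropyranone ring.
4. Stereochemistry: both side-chain centres come from the epoxide (inversion at the arylated carbon, carbinol carbon untouched); C2' comes from an (R)-BINOL–titanium catalyst (Re-face attack on acetaldehyde corresponds to S).

Key step: step 10

Remark: coumarin atoms are numbered O1, C2–C8a and dihydropyranone atoms O1', C2'–C6'; the purchased dibenzyl ether 1 is used in place of 1-bromo-3,5-dimethoxybenzene because benzyl ethers can later be removed without harming the silyl ether or the aldehyde. Abbreviations: TBS = tert-butyldimethylsilyl, TMS = trimethylsilyl.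

**Step 1**
Reactants: 1 1,3-bis(benzyloxy)-5-bromobenzene; 2 (2R,3R)-2,3-epoxybutane
Product: 4 (2R,3R)-3-[3,5-bis(benzyloxy)phenyl]butan-2-ol, via aryl Grignard reagent 3 (not isolated)
Conditions: Mg, THF, reflux; then CuI (copper monoiodide, 10 mol%), 2, THF, −30 → 0 °C
Reagents that add atoms: none
Why: Copper-catalysed SN2 opening of an epoxide by an aryl Grignard reagent, in which the C2-symmetric trans-epoxide offers two equivalent carbons, attack inverts the arylated carbon and leaves the carbinol carbon untouched, so the (2R,3R)-epoxide should give the erythro (2R,3R)-alcohol and both side-chain stereocentres are set here.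

**Step 2**
Reactants: 4 (2R,3R)-3-[3,5-bis(benzyloxy)phenyl]butan-2-ol
Product: 5 1,3-bis(benzyloxy)-5-[(2R,3R)-3-(tert-butyldimethylsilyloxy)butan-2-yl]benzene
Conditions: TBSCl, imidazole, DMF, rt
Reagents that add atoms: tert-butyldimethylsilyl chloride (TBSCl), CC(C)(C)[Si](C)(C)Cl
Why: Standard silylation of a secondary alcohol, which keeps the hydroxyl from quenching the organolithiums, from closing a lactol onto the later ortho aldehyde and from adding to C4 of the later 3-acylcoumarins.

**Step 3**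
Reactants: 5 1,3-bis(benzyloxy)-5-[(2R,3R)-3-(tert-butyldimethylsilyloxy)butan-2-yl]benzene
Product: 7 1,5-bis(benzyloxy)-2,4-dibromo-3-[(2R,3R)-3-(tert-butyldimethylsilyloxy)butan-2-yl]benzene, via monobromide 6 (not isolated)
Conditions: NBS (2.1 equiv), MeCN, 0 °C → rt, dark
Reagents that add atoms: N-bromosuccinimide (NBS), O=C1CCC(=O)N1Br
Why: Electrophilic aromatic bromination in which each benzyloxy group directs para, to the two positions flanking the side chain, while the position between the two ether oxygens is the slowest site of a resorcinol diether (the 4,6-dihalogenation pattern of 5-alkylresorcinols), and NBS releases no HBr that could cleave the silyl ether.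

**Step 4**
Reactants: 7 1,5-bis(benzyloxy)-2,4-dibromo-3-[(2R,3R)-3-(tert-butyldimethylsilyloxy)butan-2-yl]benzene
Product: 9 1,5-bis(benzyloxy)-2-bromo-4-methyl-3-[(2R,3R)-3-(tert-butyldimethylsilyloxy)butan-2-yl]benzene, via aryllithium 8 (not isolated)
Conditions: n-BuLi (1.05 equiv), THF, −78 °C; MeI, −78 °C → rt
Reagents that add atoms: iodomethane (MeI), CI
Why: Bromine–lithium exchange with one equivalent of n-BuLi followed by SN2 methylation of the aryllithium, the two bromines being interconverted by rotation about the aryl–side-chain bond so that single exchange should give one compound.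

**Step 5**
Reactants: 9 1,5-bis(benzyloxy)-2-bromo-4-methyl-3-[(2R,3R)-3-(tert-butyldimethylsilyloxy)butan-2-yl]benzene
Product: 11 4,6-bis(benzyloxy)-3-methyl-2-[(2R,3R)-3-(tert-butyldimethylsilyloxy)butan-2-yl]benzaldehyde, via aryllithium 10 (not isolated)
Conditions: n-BuLi, THF, −78 °C; DMF, −78 → 0 °C
Reagents that add atoms: N,N-dimethylformamide (DMF), CN(C)C=O
Why: Bromine–lithium exchange and Bouveault formylation with DMF place the aldehyde exactly where the second bromine sat, so no choice between ring positions is involved.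

**Step 6**
Reactants: 11 4,6-bis(benzyloxy)-3-methyl-2-[(2R,3R)-3-(tert-butyldimethylsilyloxy)butan-2-yl]benzaldehyde
Product: 12 4,6-dihydroxy-3-methyl-2-[(2R,3R)-3-(tert-butyldimethylsilyloxy)butan-2-yl]benzaldehyde
Conditions: H2 (1 atm), Pd/C, EtOAc, rt
Reagents that add atoms: none
Why: Hydrogenolysis of aryl benzyl ethers over palladium, in which the silyl ether is inert and the aldehyde, flanked by two ortho substituents on an electron-rich ring, should be reduced much more slowly than the ethers are cleaved if hydrogen uptake is stopped in time.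

**Step 7**
Reactants: 12 4,6-dihydroxy-3-methyl-2-[(2R,3R)-3-(tert-butyldimethylsilyloxy)butan-2-yl]benzaldehyde; 13 4-hydroxy-6-methyl-2H-pyran-2-one (triacetic acid lactone)
Product: 15 7-hydroxy-6-methyl-3-(3-oxobutanoyl)-5-[(2R,3R)-3-(tert-butyldimethylsilyloxy)butan-2-yl]-2H-chromen-2-one, via Knoevenagel adduct 14 (not isolated)
Conditions: piperidine (cat.), EtOH, reflux
Reagents that add atoms: none
Why: Knoevenagel condensation at C3 of the pyranone gives the arylidene dione, whose lactone carbonyl is then attacked by the ortho phenol (intramolecular transacylation) so that the pyranone opens and the coumarin closes with the acetoacetyl chain at C3, the known ring transformation of salicylaldehydes with triacetic acid lactone.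

**Step 8**
Reactants: 15 7-hydroxy-6-methyl-3-(3-oxobutanoyl)-5-[(2R,3R)-3-(tert-butyldimethylsilyloxy)butan-2-yl]-2H-chromen-2-one
Product: 16 7-(tert-butyldimethylsilyloxy)-6-methyl-3-(3-oxobutanoyl)-5-[(2R,3R)-3-(tert-butyldimethylsilyloxy)butan-2-yl]-2H-chromen-2-one
Conditions: TBSCl, imidazole, CH2Cl2, 0 °C → rt
Reagents that add atoms: tert-butyldimethylsilyl chloride (TBSCl), CC(C)(C)[Si](C)(C)Cl
Why: Silylation of the acidic 7-hydroxycoumarin phenol, any silyl enol ether formed on the diketone being hydrolysed again on aqueous work-up.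

**Step 9**
Reactants: 16 7-(tert-butyldimethylsilyloxy)-6-methyl-3-(3-oxobutanoyl)-5-[(2R,3R)-3-(tert-butyldimethylsilyloxy)butan-2-yl]-2H-chromen-2-one
Product: 17 7-(tert-butyldimethylsilyloxy)-5-[(2R,3R)-3-(tert-butyldimethylsilyloxy)butan-2-yl]-6-methyl-3-[(1Z)-1,3-bis(trimethylsilyloxy)buta-1,3-dien-1-yl]-2H-chromen-2-one
Conditions: TMSOTf (2.5 equiv), Et3N (3.5 equiv), Et2O, 0 °C → rt; salts removed under argon, used crude
Reagents that add atoms: trimethylsilyl trifluoromethanesulfonate (TMSOTf), C[Si](C)(C)OS(=O)(=O)C(F)(F)F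
Why: Soft enolisation and double O-silylation of a β-diketone (Simchen conditions for 1,3-bis(silyloxy)dienes), in which the chelated enol is silylated first and the second silylation can only take a proton from the terminal methyl group, so the diene should form without any strong or nucleophilic base touching the coumarin.

**Step 10**
Reactants: 17 7-(tert-butyldimethylsilyloxy)-5-[(2R,3R)-3-(tert-butyldimethylsilyloxy)butan-2-yl]-6-methyl-3-[(1Z)-1,3-bis(trimethylsilyloxy)buta-1,3-dien-1-yl]-2H-chromen-2-one; 18 acetaldehyde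
Product: 21 7-(tert-butyldimethylsilyloxy)-5-[(2R,3R)-3-(tert-butyldimethylsilyloxy)butan-2-yl]-6-methyl-3-[(2S)-2-methyl-4-oxo-3,4-dihydro-2H-pyran-6-yl]-2H-chromen-2-one, via silylated aldol adduct 19 (not isolated), via hydroxy diketone 20 (not isolated)
Conditions: Ti(OiPr)4 (20 mol%), (R)-BINOL (20 mol%), 4 Å MS, THF, freshly distilled MeCHO (5 equiv), −78 °C → rt; then TFA, CH2Cl2, 0 °C
Reagents that add atoms: none
Why: The BINOL-bound tetravalent titanium centre activates acetaldehyde and the unsubstituted CH2 terminus of the diene adds to its carbonyl carbon (vinylogous Mukaiyama aldol, C2'–C3') to give silylated aldol 19, after which TFA removes the trimethylsilyl groups to hydroxy diketone 20, whose C2' hydroxyl adds to C6' with loss of water (O1'–C6'). The closest known reaction type is the Ti(OiPr)4/BINOL-catalysed aldol–cyclocondensation of aldehydes with 1,3-bis(trimethylsilyloxy)dienes of β-diketones, a formal hetero-Diels–Alder route to 2-substituted 2,3-dihydro-4H-pyran-4-ones. The ring closes by 6-endo-trig conjugate addition of the hydroxyl to the enolised C4'–C5'=C6' unit followed by elimination, which is equivalent to 6-exo-trig hemiketal formation at the C6' ketone and dehydration. C2' is under catalyst control: the (R)-BINOL complex is expected to expose the Re face of acetaldehyde, which corresponds to the (S) centre, and the side-chain stereocentres lie too far away to interfere. The step needs attack through the diene terminus and not through C5' or the coumarin C3=C4 bond, which the higher nucleophilicity and lower hindrance of the terminal silyl enol ether carbon should secure, and it needs the TBS ethers to outlast the acid, which a short, cold, anhydrous TFA treatment should allow (partial loss of the alkyl TBS group would not matter, since step 11 removes it).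

**Step 11**
Reactants: 21 7-(tert-butyldimethylsilyloxy)-5-[(2R,3R)-3-(tert-butyldimethylsilyloxy)butan-2-yl]-6-methyl-3-[(2S)-2-methyl-4-oxo-3,4-dihydro-2H-pyran-6-yl]-2H-chromen-2-one
Product: 22 7-hydroxy-5-[(2R,3R)-3-hydroxybutan-2-yl]-6-methyl-3-[(2S)-2-methyl-4-oxo-3,4-dihydro-2H-pyran-6-yl]-2H-chromen-2-one
Conditions: HF·pyridine, pyridine, THF, 0 °C → rt
Reagents that add atoms: none
Why: Fluoride cleavage of the aryl and alkyl TBS ethers under acidic buffering, chosen because basic fluoride could open the dihydropyranone by retro-oxa-Michael reaction and erode C2' or attack the lactone, so no stereocentre should be touched.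

**Compound list**

1 | 1,3-bis(benzyloxy)-5-bromobenzene | Brc1cc(OCc2ccccc2)cc(OCc2ccccc2)c1 | starting material
2 | (2R,3R)-2,3-epoxybutane | C[C@H]1O[C@@H]1C | starting material
3 | [3,5-bis(benzyloxy)phenyl]magnesium bromide | Br[Mg]c1cc(OCc2ccccc2)cc(OCc2ccccc2)c1 | intermediate
4 | (2R,3R)-3-[3,5-bis(benzyloxy)phenyl]butan-2-ol | O(Cc1ccccc1)c1cc(OCc2ccccc2)cc(c1)[C@@H](C)[C@@H](C)O | intermediate
5 | 1,3-bis(benzyloxy)-5-[(2R,3R)-3-(tert-butyldimethylsilyloxy)butan-2-yl]benzene | O(Cc1ccccc1)c1cc(OCc2ccccc2)cc(c1)[C@@H](C)[C@@H](C)O[Si](C)(C)C(C)(C)C | intermediate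
6 | 1,5-bis(benzyloxy)-2-bromo-3-[(2R,3R)-3-(tert-butyldimethylsilyloxy)butan-2-yl]benzene | Brc1c(OCc2ccccc2)cc(OCc2ccccc2)cc1[C@@H](C)[C@@H](C)O[Si](C)(C)C(C)(C)C | intermediate
7 | 1,5-bis(benzyloxy)-2,4-dibromo-3-[(2R,3R)-3-(tert-butyldimethylsilyloxy)butan-2-yl]benzene | Brc1c(OCc2ccccc2)cc(OCc2ccccc2)c(Br)c1[C@@H](C)[C@@H](C)O[Si](C)(C)C(C)(C)C | intermediate
8 | {4,6-bis(benzyloxy)-3-bromo-2-[(2R,3R)-3-(tert-butyldimethylsilyloxy)butan-2-yl]phenyl}lithium | [Li]c1c(OCc2ccccc2)cc(OCc2ccccc2)c(Br)c1[C@@H](C)[C@@H](C)O[Si](C)(C)C(C)(C)C | intermediate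
9 | 1,5-bis(benzyloxy)-2-bromo-4-methyl-3-[(2R,3R)-3-(tert-butyldimethylsilyloxy)butan-2-yl]benzene | Cc1c(OCc2ccccc2)cc(OCc2ccccc2)c(Br)c1[C@@H](C)[C@@H](C)O[Si](C)(C)C(C)(C)C | intermediate
10 | {4,6-bis(benzyloxy)-3-methyl-2-[(2R,3R)-3-(tert-butyldimethylsilyloxy)butan-2-yl]phenyl}lithium | Cc1c(OCc2ccccc2)cc(OCc2ccccc2)c([Li])c1[C@@H](C)[C@@H](C)O[Si](C)(C)C(C)(C)C | intermediate
11 | 4,6-bis(benzyloxy)-3-methyl-2-[(2R,3R)-3-(tert-butyldimethylsilyloxy)butan-2-yl]benzaldehyde | Cc1c(OCc2ccccc2)cc(OCc2ccccc2)c(C=O)c1[C@@H](C)[C@@H](C)O[Si](C)(C)C(C)(C)C | intermediate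
12 | 4,6-dihydroxy-3-methyl-2-[(2R,3R)-3-(tert-butyldimethylsilyloxy)butan-2-yl]benzaldehyde | Cc1c(O)cc(O)c(C=O)c1[C@@H](C)[C@@H](C)O[Si](C)(C)C(C)(C)C | intermediate
13 | 4-hydroxy-6-methyl-2H-pyran-2-one (triacetic acid lactone) | Cc1cc(O)cc(=O)o1 | starting material
14 | 3-{4,6-dihydroxy-3-methyl-2-[(2R,3R)-3-(tert-butyldimethylsilyloxy)butan-2-yl]benzylidene}-6-methyl-2H-pyran-2,4(3H)-dione (alkene geometry not defined) | CC1=CC(=O)C(=Cc2c(O)cc(O)c(C)c2[C@@H](C)[C@@H](C)O[Si](C)(C)C(C)(C)C)C(=O)O1 | intermediate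
15 | 7-hydroxy-6-methyl-3-(3-oxobutanoyl)-5-[(2R,3R)-3-(tert-butyldimethylsilyloxy)butan-2-yl]-2H-chromen-2-one (drawn as the diketone, largely enolised) | Cc1c(O)cc2oc(=O)c(C(=O)CC(C)=O)cc2c1[C@@H](C)[C@@H](C)O[Si](C)(C)C(C)(C)C | intermediate
16 | 7-(tert-butyldimethylsilyloxy)-6-methyl-3-(3-oxobutanoyl)-5-[(2R,3R)-3-(tert-butyldimethylsilyloxy)butan-2-yl]-2H-chromen-2-one | Cc1c(O[Si](C)(C)C(C)(C)C)cc2oc(=O)c(C(=O)CC(C)=O)cc2c1[C@@H](C)[C@@H](C)O[Si](C)(C)C(C)(C)C | intermediate
17 | 7-(tert-butyldimethylsilyloxy)-5-[(2R,3R)-3-(tert-butyldimethylsilyloxy)butan-2-yl]-6-methyl-3-[(1Z)-1,3-bis(trimethylsilyloxy)buta-1,3-dien-1-yl]-2H-chromen-2-one | Cc1c(O[Si](C)(C)C(C)(C)C)cc2oc(=O)c(/C(O[Si](C)(C)C)=C/C(=C)O[Si](C)(C)C)cc2c1[C@@H](C)[C@@H](C)O[Si](C)(C)C(C)(C)C | intermediate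
18 | acetaldehyde | CC=O | starting material
19 | 7-(tert-butyldimethylsilyloxy)-5-[(2R,3R)-3-(tert-butyldimethylsilyloxy)butan-2-yl]-6-methyl-3-[(1Z,5S)-3-oxo-1,5-bis(trimethylsilyloxy)hex-1-en-1-yl]-2H-chromen-2-one | Cc1c(O[Si](C)(C)C(C)(C)C)cc2oc(=O)c(/C(O[Si](C)(C)C)=C/C(=O)C[C@H](C)O[Si](C)(C)C)cc2c1[C@@H](C)[C@@H](C)O[Si](C)(C)C(C)(C)C | intermediate
20 | 7-(tert-butyldimethylsilyloxy)-5-[(2R,3R)-3-(tert-butyldimethylsilyloxy)butan-2-yl]-3-[(5S)-5-hydroxy-3-oxohexanoyl]-6-methyl-2H-chromen-2-one | Cc1c(O[Si](C)(C)C(C)(C)C)cc2oc(=O)c(C(=O)CC(=O)C[C@H](C)O)cc2c1[C@@H](C)[C@@H](C)O[Si](C)(C)C(C)(C)C | intermediate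
21 | 7-(tert-butyldimethylsilyloxy)-5-[(2R,3R)-3-(tert-butyldimethylsilyloxy)butan-2-yl]-6-methyl-3-[(2S)-2-methyl-4-oxo-3,4-dihydro-2H-pyran-6-yl]-2H-chromen-2-one | Cc1c(O[Si](C)(C)C(C)(C)C)cc2oc(=O)c(C3=CC(=O)C[C@H](C)O3)cc2c1[C@@H](C)[C@@H](C)O[Si](C)(C)C(C)(C)C | intermediate
22 | 7-hydroxy-5-[(2R,3R)-3-hydroxybutan-2-yl]-6-methyl-3-[(2S)-2-methyl-4-oxo-3,4-dihydro-2H-pyran-6-yl]-2H-chromen-2-one | Cc1c(O)cc2oc(=O)c(C3=CC(=O)C[C@H](C)O3)cc2c1[C@@H](C)[C@@H](C)O | target

**Step count and risks**

Total steps: 11. Longest linear sequence: 11 steps (1 to 22).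

Step 10. What may go wrong is weak enantioface discrimination on the small, enolisable acetaldehyde (giving C2' epimers that differ only at a remote centre), self-condensation of acetaldehyde on the Lewis acid, or hydrolysis of the diene before it reacts. The sense of induction would first be confirmed on the diene of benzoylacetone. Fallback: C2' is taken from the chiral pool and the ring is closed from a preformed (S)-δ-oxygenated diketone. Methyl (S)-3-hydroxybutanoate is silylated (TBSCl, imidazole) to methyl (3S)-3-(tert-butyldimethylsilyloxy)butanoate F1. F1 acylates the dianion of methyl acetoacetate (NaH, then n-BuLi, THF, 0 °C; Claisen condensation) to give methyl (7S)-7-(tert-butyldimethylsilyloxy)-3,5-dioxooctanoate F2. DBU in hot toluene lactonises F2 to 4-hydroxy-6-[(2S)-2-(tert-butyldimethylsilyloxy)propyl]-2H-pyran-2-one F3, a triacetic acid lactone that already carries the future C2'. Setting out from salicylaldehyde 12, the condensation of step 7 is repeated with F3 in place of 13 and should give 7-hydroxy-6-methyl-3-[(5S)-5-(tert-butyldimethylsilyloxy)-3-oxohexanoyl]-5-[(2R,3R)-3-(tert-butyldimethylsilyloxy)butan-2-yl]-2H-chromen-2-one F4. Aqueous HF in MeCN then removes both silyl groups, and the freed C2' hydroxyl closes onto C6' with loss of water (a little TFA completes the dehydration if needed). The sequence comes back to the route at target 22.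

Step 7. What may go wrong is a slow intermolecular Knoevenagel addition, because the aldehyde of 12 is flanked by a hydroxyl and a branched alkyl group, so that the lactone is consumed by self-condensation or double addition instead. Fallback: the ester bond is made first and the C3–C4 bond is closed intramolecularly. Setting out from 12, the unhindered para hydroxyl is silylated selectively (TBSCl, imidazole, 0 °C) to give 4-(tert-butyldimethylsilyloxy)-6-hydroxy-3-methyl-2-[(2R,3R)-3-(tert-butyldimethylsilyloxy)butan-2-yl]benzaldehyde F5. Heating F5 with 2,2,6-trimethyl-4H-1,3-dioxin-4-one in toluene (acetylketene transfer) gives 2-formyl-4-methyl-5-(tert-butyldimethylsilyloxy)-3-[(2R,3R)-3-(tert-butyldimethylsilyloxy)butan-2-yl]phenyl 3-oxobutanoate F6, which is not isolated. Catalytic Et3N closes F6 by intramolecular Knoevenagel condensation to 3-acetyl-7-(tert-butyldimethylsilyloxy)-6-methyl-5-[(2R,3R)-3-(tert-butyldimethylsilyloxy)butan-2-yl]-2H-chromen-2-one F7. A crossed Claisen acylation under soft enolisation (MgBr2·OEt2, i-Pr2NEt, 1-acetylbenzotriazole, CH2Cl2) then adds the second acetyl unit and comes back to the route at 16.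

Step 6. What may go wrong is over-reduction, the aldehyde being carried on to the benzylic alcohol or the methyl group while the second benzyl ether is still being cleaved. Fallback: the benzyl groups are removed before the aldehyde exists. Setting out from bromide 9, hydrogenation over Pd/C in the presence of NaOAc (MeOH–EtOAc) cleaves both benzyl ethers and the carbon–bromine bond to give 4-methyl-5-[(2R,3R)-3-(tert-butyldimethylsilyloxy)butan-2-yl]benzene-1,3-diol F8. Vilsmeier–Haack formylation of this free resorcinol (POCl3, DMF, MeCN, 0 °C, then aqueous NaOAc) is expected to go para to one hydroxyl and ortho to the other, next to the side chain, as it does for orcinol. It comes back to the route at 12.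

**Further compounds**

F1 | step 10 | methyl (3S)-3-(tert-butyldimethylsilyloxy)butanoate | C[C@H](O[Si](C)(C)C(C)(C)C)CC(=O)OC
F2 | step 10 | methyl (7S)-7-(tert-butyldimethylsilyloxy)-3,5-dioxooctanoate | C[C@H](O[Si](C)(C)C(C)(C)C)CC(=O)CC(=O)CC(=O)OC
F3 | step 10 | 4-hydroxy-6-[(2S)-2-(tert-butyldimethylsilyloxy)propyl]-2H-pyran-2-one | C[C@H](O[Si](C)(C)C(C)(C)C)Cc1cc(O)cc(=O)o1
F4 | step 10 | 7-hydroxy-6-methyl-3-[(5S)-5-(tert-butyldimethylsilyloxy)-3-oxohexanoyl]-5-[(2R,3R)-3-(tert-butyldimethylsilyloxy)butan-2-yl]-2H-chromen-2-one | Cc1c(O)cc2oc(=O)c(C(=O)CC(=O)C[C@H](C)O[Si](C)(C)C(C)(C)C)cc2c1[C@@H](C)[C@@H](C)O[Si](C)(C)C(C)(C)C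
F5 | step 7 | 4-(tert-butyldimethylsilyloxy)-6-hydroxy-3-methyl-2-[(2R,3R)-3-(tert-butyldimethylsilyloxy)butan-2-yl]benzaldehyde | Cc1c(O[Si](C)(C)C(C)(C)C)cc(O)c(C=O)c1[C@@H](C)[C@@H](C)O[Si](C)(C)C(C)(C)C
F6 | step 7 | 2-formyl-4-methyl-5-(tert-butyldimethylsilyloxy)-3-[(2R,3R)-3-(tert-butyldimethylsilyloxy)butan-2-yl]phenyl 3-oxobutanoate | Cc1c(O[Si](C)(C)C(C)(C)C)cc(OC(=O)CC(C)=O)c(C=O)c1[C@@H](C)[C@@H](C)O[Si](C)(C)C(C)(C)C
F7 | step 7 | 3-acetyl-7-(tert-butyldimethylsilyloxy)-6-methyl-5-[(2R,3R)-3-(tert-butyldimethylsilyloxy)butan-2-yl]-2H-chromen-2-one | Cc1c(O[Si](C)(C)C(C)(C)C)cc2oc(=O)c(C(C)=O)cc2c1[C@@H](C)[C@@H](C)O[Si](C)(C)C(C)(C)C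
F8 | step 6 | 4-methyl-5-[(2R,3R)-3-(tert-butyldimethylsilyloxy)butan-2-yl]benzene-1,3-diol | Cc1c(O)cc(O)cc1[C@@H](C)[C@@H](C)O[Si](C)(C)C(C)(C)C
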